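**Strategy.** The route rests on disconnecting the lactone O–C6 bond. In the target, the lactone oxygen on C6, the C4=C5 olefin and the C15 hydroxyl form a 1,4-dioxygenated allylic array on the ten-membered carbocycle (ring A) – the signature of an SN2′ opening of a C4–C15 spiro-oxirane across a C5=C6 olefin. In the key step the C12 acrylic acid on C7 attacks C6 of a macrocyclic (Z,Z)-2,2-divinyloxirane: one operation closes the γ-lactone (ring B), sets C6, creates the cis C4=C5 bond of the diene and frees the 15-OH. The precursor is a ten-membered divinyl spiro-oxirane seco-acid, built by Sharpless epoxidation, a chloroacetyl linchpin, indium pentadienylation and ring-closing metathesis.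

Key step: step 17

Remark: atoms are numbered C1–C15 as in the germacrane skeleton of the target (C6 lactone carbinol, C12 lactone carbonyl, C15 hydroxymethyl carbon); the oxirane carbon C4 is formed without control in step 6, both epimers are carried on, and this centre is left unspecified in the SMILES because it becomes trigonal in step 17.

Step 1
Reactants: 1 tert-butyl(but-3-yn-1-yloxy)dimethylsilane
Product: 3 (E)-5-[(tert-butyldimethylsilyl)oxy]-3-methylpent-2-en-1-ol, via alkenyldimethylalane 2 (not isolated)
Conditions: Me3Al, Cp2ZrCl2 (25 mol%), CH2Cl2, 0 °C to rt; n-BuLi, THF, −78 °C; (CH2O)n, −78 °C to rt; H2O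
Reagents that add atoms: trimethylaluminium C[Al](C)C; formaldehyde (from paraformaldehyde) C=O
Why: Negishi zirconium-catalysed carboalumination adds methyl and aluminium syn across the terminal alkyne, and the butyl ate complex of alane 2 is hydroxymethylated with retention, which fixes the E geometry of the future C1=C10 unit.

Step 2
Reactants: 3 (E)-5-[(tert-butyldimethylsilyl)oxy]-3-methylpent-2-en-1-ol
Product: 4 [(2R,3R)-3-{2-[(tert-butyldimethylsilyl)oxy]ethyl}-3-methyloxiran-2-yl]methanol
Conditions: Ti(OiPr)4 (10 mol%), D-(−)-diethyl tartrate (12 mol%), t-BuOOH, 4 Å molecular sieves, CH2Cl2, −20 °C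
Reagents that add atoms: tert-butyl hydroperoxide CC(C)(C)OO
Why: Sharpless asymmetric epoxidation of the E allylic alcohol under reagent control by D-(−)-diethyl tartrate should give the (2R,3R)-epoxide, which sets C1 and C10 of the target as the trans-oxirane.

Step 3
Reactants: 4 [(2R,3R)-3-{2-[(tert-butyldimethylsilyl)oxy]ethyl}-3-methyloxiran-2-yl]methanol
Product: 5 (2S,3R)-3-{2-[(tert-butyldimethylsilyl)oxy]ethyl}-3-methyloxirane-2-carbaldehyde
Conditions: Dess–Martin periodinane, pyridine, CH2Cl2, 0 °C
Reagents that add atoms: none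
Why: Dess–Martin oxidation under pyridine buffering should give the α,β-epoxy aldehyde without opening the oxirane or epimerizing C1 (the descriptor changes only by priority).

Step 4
Reactants: 5 (2S,3R)-3-{2-[(tert-butyldimethylsilyl)oxy]ethyl}-3-methyloxirane-2-carbaldehyde
Product: 6 tert-butyl{2-[(2R,3R)-3-ethynyl-2-methyloxiran-2-yl]ethoxy}dimethylsilane
Conditions: dimethyl (1-diazo-2-oxopropyl)phosphonate, K2CO3, MeOH, 0 °C to rt
Reagents that add atoms: dimethyl (1-diazo-2-oxopropyl)phosphonate COP(=O)(OC)C(=[N+]=[N-])C(C)=O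
Why: Ohira–Bestmann (Seyferth–Gilbert) homologation converts the aldehyde into the terminal alkyne under mild carbonate conditions that leave the oxirane and the silyl ether intact.

Step 5
Reactants: 6 tert-butyl{2-[(2R,3R)-3-ethynyl-2-methyloxiran-2-yl]ethoxy}dimethylsilane; 7 2-chloro-N-methoxy-N-methylacetamide
Product: 9 1-chloro-4-[(2R,3R)-3-{2-[(tert-butyldimethylsilyl)oxy]ethyl}-3-methyloxiran-2-yl]but-3-yn-2-one, via lithium acetylide 8 (not isolated)
Conditions: n-BuLi, THF, −78 °C; then 7, −78 to −40 °C; H2O
Reagents that add atoms: none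
Why: Weinreb ketone synthesis: the lithium acetylide adds once to the amide, whose chelated tetrahedral intermediate collapses only on work-up, giving the chloromethyl ynone that brings in C4 and C15.

Step 6
Reactants: 9 1-chloro-4-[(2R,3R)-3-{2-[(tert-butyldimethylsilyl)oxy]ethyl}-3-methyloxiran-2-yl]but-3-yn-2-one
Product: 11 tert-butyl{2-[(2R,3R)-3-[(2-ethenyloxiran-2-yl)ethynyl]-2-methyloxiran-2-yl]ethoxy}dimethylsilane (C4 epimer mixture), via chlorohydrin magnesium alkoxide 10 (not isolated)
Conditions: CH2=CHMgBr, THF, −78 °C; then rt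
Reagents that add atoms: vinylmagnesium bromide C=C[Mg]Br
Why: Grignard 1,2-addition to the ynone carbonyl gives the tertiary chlorohydrin alkoxide, which closes to the oxirane by intramolecular Williamson displacement on warming; the new C4 centre is not controlled and need not be, since it is destroyed in step 17.

Step 7
Reactants: 11 tert-butyl{2-[(2R,3R)-3-[(2-ethenyloxiran-2-yl)ethynyl]-2-methyloxiran-2-yl]ethoxy}dimethylsilane (C4 epimer mixture)
Product: 12 tert-butyl{2-[(2R,3R)-3-[(Z)-2-(2-ethenyloxiran-2-yl)ethenyl]-2-methyloxiran-2-yl]ethoxy}dimethylsilane (C4 epimer mixture)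
Conditions: H2 (1 atm), Pd/CaCO3 poisoned with Pb(OAc)2 (Lindlar catalyst), quinoline, EtOAc, rt
Reagents that add atoms: none
Why: Lindlar semihydrogenation delivers hydrogen syn to the internal alkyne and so gives the Z C2=C3 olefin, while the poisoned catalyst should spare the terminal vinyl group and both oxiranes.

Step 8
Reactants: 12 tert-butyl{2-[(2R,3R)-3-[(Z)-2-(2-ethenyloxiran-2-yl)ethenyl]-2-methyloxiran-2-yl]ethoxy}dimethylsilane (C4 epimer mixture)
Product: 13 2-[(2R,3R)-3-[(Z)-2-(2-ethenyloxiran-2-yl)ethenyl]-2-methyloxiran-2-yl]ethan-1-ol (C4 epimer mixture)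
Conditions: Bu4NF, THF, 0 °C
Reagents that add atoms: none
Why: Fluoride desilylation removes the primary silyl ether and leaves the base-stable oxiranes and olefins untouched.

Step 9
Reactants: 13 2-[(2R,3R)-3-[(Z)-2-(2-ethenyloxiran-2-yl)ethenyl]-2-methyloxiran-2-yl]ethan-1-ol (C4 epimer mixture)
Product: 14 2-[(2R,3R)-3-[(Z)-2-(2-ethenyloxiran-2-yl)ethenyl]-2-methyloxiran-2-yl]acetaldehyde (C4 epimer mixture)
Conditions: Dess–Martin periodinane, pyridine, CH2Cl2, 0 °C; used crude at once
Reagents that add atoms: none
Why: Buffered Dess–Martin oxidation should give the β,γ-epoxy aldehyde (C8), which is taken on immediately to avoid β-elimination of the oxirane.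

Step 10
Reactants: 15 acryloyl chloride; 16 2-(trimethylsilyl)ethanol
Product: 17 2-(trimethylsilyl)ethyl acrylate
Conditions: Et3N, CH2Cl2, 0 °C
Reagents that add atoms: none
Why: Acylation of the alcohol by the acid chloride gives the fluoride-labile ester that later allows the acid to be unmasked without acid or base.

Step 11
Reactants: 17 2-(trimethylsilyl)ethyl acrylate; 18 acrolein
Product: 19 2-(trimethylsilyl)ethyl 3-hydroxy-2-methylidenepent-4-enoate (racemic)
Conditions: DABCO (20 mol%), 1,4-dioxane/H2O, rt
Reagents that add atoms: none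
Why: Morita–Baylis–Hillman reaction: the amine adds to the acrylate and the resulting enolate attacks the acrolein carbonyl, giving the bis-allylic alcohol whose carbinol centre is removed in the next step.

Step 12
Reactants: 19 2-(trimethylsilyl)ethyl 3-hydroxy-2-methylidenepent-4-enoate (racemic)
Product: 20 2-(trimethylsilyl)ethyl (2Z)-2-(bromomethyl)penta-2,4-dienoate
Conditions: NBS, Me2S, CH2Cl2, 0 °C to rt
Reagents that add atoms: N-bromosuccinimide BrN1C(=O)CCC1=O
Why: Corey–Kim-type activation of the hydroxyl and attack of bromide with allylic transposition (SN2′) should give the conjugated, thermodynamically preferred 2Z bromide, in which the vinyl group is cis to CH2Br.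

Step 13
Reactants: 14 2-[(2R,3R)-3-[(Z)-2-(2-ethenyloxiran-2-yl)ethenyl]-2-methyloxiran-2-yl]acetaldehyde (C4 epimer mixture); 20 2-(trimethylsilyl)ethyl (2Z)-2-(bromomethyl)penta-2,4-dienoate
Product: 21 2-(trimethylsilyl)ethyl (3R,4R)-3-ethenyl-5-[(2R,3R)-3-[(Z)-2-(2-ethenyloxiran-2-yl)ethenyl]-2-methyloxiran-2-yl]-4-hydroxy-2-methylidenepentanoate (C4 epimer mixture)
Conditions: indium powder, THF/pH 7 phosphate buffer (3:1), 0 °C to rt
Reagents that add atoms: none
Why: Indium-mediated Barbier allylation: the ester-substituted pentadienylindium reacts at its γ-carbon through a chair Zimmerman–Traxler transition state with the Z-placed vinyl group axial, which should give the syn C7/C8 pair, and the aldehyde face is chosen by the neighbouring C10 oxirane (indium bridging the aldehyde and oxirane oxygens, attack on the face opposite the oxirane carbon C1), which should favour the 7R,8R isomer.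

Step 14
Reactants: 22 4-methylfuran-2(5H)-one
Product: 24 (2Z)-4-acetoxy-3-methylbut-2-enoic acid, via sodium hydroxyenoate 23 (not isolated)
Conditions: NaOH (1.0 equiv), H2O, rt; evaporate; Ac2O, pyridine, 0 °C; cold 1 M HCl
Reagents that add atoms: sodium hydroxide [Na+].[OH-]; acetic anhydride CC(=O)OC(C)=O
Why: Saponification opens the butenolide with the ring-enforced Z geometry retained, and acetylation of the primary allylic hydroxyl of the dry carboxylate salt before acidification blocks relactonization.

Step 15
Reactants: 21 2-(trimethylsilyl)ethyl (3R,4R)-3-ethenyl-5-[(2R,3R)-3-[(Z)-2-(2-ethenyloxiran-2-yl)ethenyl]-2-methyloxiran-2-yl]-4-hydroxy-2-methylidenepentanoate (C4 epimer mixture); 24 (2Z)-4-acetoxy-3-methylbut-2-enoic acid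
Product: 25 2-(trimethylsilyl)ethyl (3R,4R)-4-{[(2Z)-4-acetoxy-3-methylbut-2-enoyl]oxy}-3-ethenyl-5-[(2R,3R)-3-[(Z)-2-(2-ethenyloxiran-2-yl)ethenyl]-2-methyloxiran-2-yl]-2-methylidenepentanoate (C4 epimer mixture)
Conditions: DCC, DMAP (10 mol%), CH2Cl2, −10 to 0 °C
Reagents that add atoms: none
Why: Steglich esterification acylates the only free hydroxyl (C8) with retention, and the low temperature should limit Z/E isomerization of the β-methyl enoate.

Step 16
Reactants: 25 2-(trimethylsilyl)ethyl (3R,4R)-4-{[(2Z)-4-acetoxy-3-methylbut-2-enoyl]oxy}-3-ethenyl-5-[(2R,3R)-3-[(Z)-2-(2-ethenyloxiran-2-yl)ethenyl]-2-methyloxiran-2-yl]-2-methylidenepentanoate (C4 epimer mixture)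
Product: 26 macrocyclic divinyl spiro-oxirane ester: ten-membered ring C1–C10 with the (1R,10R) trans-oxirane, Z C2=C3, the C4 spiro-oxirane (C15, epimer mixture), Z C5=C6, C7 (R) carrying the 2-(trimethylsilyl)ethyl acrylate unit and C8 (R) carrying the (2Z)-4-acetoxy-3-methylbut-2-enoate
Conditions: second-generation Hoveyda–Grubbs catalyst RuCl2(H2IMes)(=CH-C6H4-2-OiPr) (10 mol%), 1,4-benzoquinone (20 mol%), toluene (1 mM), 60 °C
Reagents that add atoms: none
Why: Ring-closing metathesis joins the two terminal vinyl groups with loss of ethylene, the ester-bearing tri- and 1,1-disubstituted olefins being too unreactive to compete, and the ten-membered ring with its trans-oxirane and Z C2=C3 bond should enforce the Z geometry of the new C5=C6 bond.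

Step 17
Reactants: 26 macrocyclic divinyl spiro-oxirane ester
Product: 28 target CNP0292814.1 (1R,6R,7R,8R,10R), via seco-acid 27 (not isolated)
Conditions: TASF [(Me2N)3S+ Me3SiF2−], DMF, 0 °C; then AcOH (1.1 equiv), (CF3)2CHOH, 0 °C to rt
Reagents that add atoms: none
Why: Proposed new method: fluoride-induced fragmentation of the 2-(trimethylsilyl)ethyl ester (known) frees acrylic acid 27, whose carboxyl lies five atoms from C6 and hydrogen-bonds to the tertiary, doubly allylic C4–C15 spiro-oxirane; C4–O ionization with pentadienyl-cation character is answered by collapse of the carboxylate oxygen on C6, a metal-free vinylogous (SN2′) epoxide-opening lactonization whose closest known relatives are the acid-catalysed epoxide-opening lactonization of epoxy acids and the Tsuji–Trost lactonization of vinyl epoxides with carboxylic acids. The γ-lactone (ring B) closes in a 5-exo-trig mode on the C5=C6 olefin with allylic transposition, which at the same time creates the C4=C5 bond and releases the C15 oxygen as the free primary alcohol. The new C6 stereocentre is controlled by C7: allylic 1,3-strain across the Z C5=C6 bond holds H7 in the olefin plane, so the carboxyl on C11 reaches the face that gives the trans-fused lactone (6R), and the ten-membered ring keeps C3 cis to C6, giving the ring-cis C4=C5 olefin. Because C4 becomes trigonal, both spiro-oxirane epimers should converge on one product. The step needs chemoselectivity for the C4 oxirane over the C1–C10 oxirane and regioselectivity for C6 over C4 or C2: the first is secured by the far easier ionization of a tertiary carbon flanked by two vinyl groups under carboxylic-acid-only acidity, the second by five- versus seven- or nine-membered ring formation.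

**Compound list**

1 | tert-butyl(but-3-yn-1-yloxy)dimethylsilane | C#CCCO[Si](C)(C)C(C)(C)C | starting material
2 | (E)-{4-[(tert-butyldimethylsilyl)oxy]-2-methylbut-1-en-1-yl}dimethylalane | C[Al](C)/C=C(\C)CCO[Si](C)(C)C(C)(C)C | intermediate
3 | (E)-5-[(tert-butyldimethylsilyl)oxy]-3-methylpent-2-en-1-ol | OC/C=C(\C)CCO[Si](C)(C)C(C)(C)C | intermediate
4 | [(2R,3R)-3-{2-[(tert-butyldimethylsilyl)oxy]ethyl}-3-methyloxiran-2-yl]methanol | OC[C@H]1O[C@]1(C)CCO[Si](C)(C)C(C)(C)C | intermediate
5 | (2S,3R)-3-{2-[(tert-butyldimethylsilyl)oxy]ethyl}-3-methyloxirane-2-carbaldehyde | O=C[C@H]1O[C@]1(C)CCO[Si](C)(C)C(C)(C)C | intermediate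
6 | tert-butyl{2-[(2R,3R)-3-ethynyl-2-methyloxiran-2-yl]ethoxy}dimethylsilane | C#C[C@H]1O[C@]1(C)CCO[Si](C)(C)C(C)(C)C | intermediate
7 | 2-chloro-N-methoxy-N-methylacetamide | CON(C)C(=O)CCl | starting material
8 | lithium acetylide of 6 | [Li]C#C[C@H]1O[C@]1(C)CCO[Si](C)(C)C(C)(C)C | intermediate
9 | 1-chloro-4-[(2R,3R)-3-{2-[(tert-butyldimethylsilyl)oxy]ethyl}-3-methyloxiran-2-yl]but-3-yn-2-one | ClCC(=O)C#C[C@H]1O[C@]1(C)CCO[Si](C)(C)C(C)(C)C | intermediate
10 | bromomagnesium alkoxide of the C4 chlorohydrin (C4 epimer mixture) | ClCC(O[Mg]Br)(C=C)C#C[C@H]1O[C@]1(C)CCO[Si](C)(C)C(C)(C)C | intermediate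
11 | tert-butyl{2-[(2R,3R)-3-[(2-ethenyloxiran-2-yl)ethynyl]-2-methyloxiran-2-yl]ethoxy}dimethylsilane (C4 epimer mixture) | C=CC1(CO1)C#C[C@H]2O[C@]2(C)CCO[Si](C)(C)C(C)(C)C | intermediate
12 | tert-butyl{2-[(2R,3R)-3-[(Z)-2-(2-ethenyloxiran-2-yl)ethenyl]-2-methyloxiran-2-yl]ethoxy}dimethylsilane (C4 epimer mixture) | C=CC1(CO1)/C=C\[C@H]2O[C@]2(C)CCO[Si](C)(C)C(C)(C)C | intermediate
13 | 2-[(2R,3R)-3-[(Z)-2-(2-ethenyloxiran-2-yl)ethenyl]-2-methyloxiran-2-yl]ethan-1-ol (C4 epimer mixture) | C=CC1(CO1)/C=C\[C@H]2O[C@]2(C)CCO | intermediate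
14 | 2-[(2R,3R)-3-[(Z)-2-(2-ethenyloxiran-2-yl)ethenyl]-2-methyloxiran-2-yl]acetaldehyde (C4 epimer mixture) | C=CC1(CO1)/C=C\[C@H]2O[C@]2(C)CC=O | intermediate
15 | acryloyl chloride | C=CC(=O)Cl | starting material
16 | 2-(trimethylsilyl)ethanol | C[Si](C)(C)CCO | starting material
17 | 2-(trimethylsilyl)ethyl acrylate | C=CC(=O)OCC[Si](C)(C)C | intermediate
18 | acrolein | C=CC=O | starting material
19 | 2-(trimethylsilyl)ethyl 3-hydroxy-2-methylidenepent-4-enoate (racemic) | C=CC(O)C(=C)C(=O)OCC[Si](C)(C)C | intermediate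
20 | 2-(trimethylsilyl)ethyl (2Z)-2-(bromomethyl)penta-2,4-dienoate | C=C/C=C(\CBr)C(=O)OCC[Si](C)(C)C | intermediate
21 | 2-(trimethylsilyl)ethyl (3R,4R)-3-ethenyl-5-[(2R,3R)-3-[(Z)-2-(2-ethenyloxiran-2-yl)ethenyl]-2-methyloxiran-2-yl]-4-hydroxy-2-methylidenepentanoate (C4 epimer mixture) | C=CC1(CO1)/C=C\[C@H]2O[C@]2(C)C[C@@H](O)[C@@H](C(=C)C(=O)OCC[Si](C)(C)C)C=C | intermediate
22 | 4-methylfuran-2(5H)-one | CC1=CC(=O)OC1 | starting material
23 | sodium (2Z)-4-hydroxy-3-methylbut-2-enoate | [Na+].[O-]C(=O)/C=C(/C)CO | intermediate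
24 | (2Z)-4-acetoxy-3-methylbut-2-enoic acid | OC(=O)/C=C(/C)COC(C)=O | intermediate
25 | 2-(trimethylsilyl)ethyl (3R,4R)-4-{[(2Z)-4-acetoxy-3-methylbut-2-enoyl]oxy}-3-ethenyl-5-[(2R,3R)-3-[(Z)-2-(2-ethenyloxiran-2-yl)ethenyl]-2-methyloxiran-2-yl]-2-methylidenepentanoate (C4 epimer mixture) | C=CC1(CO1)/C=C\[C@H]2O[C@]2(C)C[C@@H](OC(=O)/C=C(/C)COC(C)=O)[C@@H](C(=C)C(=O)OCC[Si](C)(C)C)C=C | intermediate
26 | macrocyclic divinyl spiro-oxirane ester (1R,7R,8R,10R; 2Z,5Z; C4 epimer mixture; 2-(trimethylsilyl)ethyl acrylate on C7, side-chain ester on C8) | C=C(C(=O)OCC[Si](C)(C)C)[C@H]1/C=C\C2(CO2)/C=C\[C@H]3O[C@]3(C)C[C@H]1OC(=O)/C=C(/C)COC(C)=O | intermediate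
27 | seco-acid: free acrylic acid of 26 (C4 epimer mixture) | C=C(C(=O)O)[C@H]1/C=C\C2(CO2)/C=C\[C@H]3O[C@]3(C)C[C@H]1OC(=O)/C=C(/C)COC(C)=O | intermediate
28 | CNP0292814.1: (1R,6R,7R,8R,10R)-1,10-epoxy-15-hydroxy-8-{[(2Z)-4-acetoxy-3-methylbut-2-enoyl]oxy}germacra-2Z,4(ring-cis),11(13)-trien-6,12-olide | C=C1C(=O)O[C@@H]2/C=C(CO)\C=C/[C@H]3O[C@]3(C)C[C@@H](OC(=O)/C=C(/C)COC(C)=O)[C@@H]12 | target

**Totals and risks**

Total step count: 17. Longest linear sequence: 13 steps (steps 1–9, 13, 15, 16, 17).

Steps most likely to fail: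

1. Step 17 (Proposed new method). What may go wrong: the ionizing spiro-oxirane may take other exits (hydride shift to a C4 aldehyde, closure at C4 to a seven-membered lactone, opening of the C1–C10 oxirane), or the carboxylate may close on the wrong face of C6. Fallback (known chemistry): it sets out from 26 and comes back at 28. After the same fluoride cleavage, seco-acid 27 is exposed at once to Pd(PPh3)4 (a zerovalent palladium complex, 5 mol%) in THF at 0 °C. Tsuji–Trost ionization of the vinyl oxirane gives a π-allylpalladium alkoxide that deprotonates the acid and is captured by the carboxylate at C6. This is the established allylic substitution of vinyl epoxides by carboxylic acids; low temperature and short contact are meant to spare the C1–C10 vinyl oxirane. No new isolated compound is needed.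

2. Step 13. What may go wrong: weak facial discrimination by the remote C10 oxirane, giving both syn diastereomers, and partial α-attack of the pentadienylindium. Fallback: it sets out from 20 and 14 and comes back at 21. Bromide 20 is converted with B2pin2 and Pd2(dba)3 into 2-(trimethylsilyl)ethyl (2E)-2-[(4,4,5,5-tetramethyl-1,3,2-dioxaborolan-2-yl)methyl]penta-2,4-dienoate F1. F1 is added to 14 under a chiral BINOL-derived phosphoric acid (TRIP, the enantiomer matched to the 8R sense) in toluene at low temperature. The catalyst, not the substrate, then selects the aldehyde face, while the closed six-membered allylboration transition state keeps the syn C7/C8 relationship.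

3. Step 16. What may go wrong: oligomerization or stalling of the ring closure (chelation of the ruthenium alkylidene by the two ester carbonyls that flank C7, strain of the ten-membered ring) and formation of the E olefin. Fallback: it sets out from 21 and comes back at 26. The order is inverted: hydroxy ester 21, which has only one ester next to C7 and a free 8-hydroxyl that can hydrogen-bond to it and fold the chain, is cyclized first under the same metathesis catalyst to the macrocyclic hydroxy ester F2. F2 is then acylated with 24 (DCC, DMAP) to give 26.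

Further compounds
F0 | step 17 | none | none
F1 | step 13 | 2-(trimethylsilyl)ethyl (2E)-2-[(4,4,5,5-tetramethyl-1,3,2-dioxaborolan-2-yl)methyl]penta-2,4-dienoate | C=C/C=C(\CB1OC(C)(C)C(C)(C)O1)C(=O)OCC[Si](C)(C)C
F2 | step 16 | macrocyclic hydroxy ester (8-O-deacyl analogue of 26; 1R,7R,8R,10R; 2Z,5Z; C4 epimer mixture) | C=C(C(=O)OCC[Si](C)(C)C)[C@H]1/C=C\C2(CO2)/C=C\[C@H]3O[C@]3(C)C[C@H]1O
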